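**Retrosynthetic overview**

1. Feature: ring A of every flavan unit is a phloroglucinol ring whose adjacent pair C4a/O1 closes ring C by bonding C4 and C2, and each interflavan bond joins C4 of the upper unit to C8 of the unit below. The C4–C3–C2 chain of an upper unit can therefore be grown as an enone from C8 of the lower unit, and threefold-symmetric phloroglucinol added to it with no regiochemical choice.
2. The target, epicatechin-(4β→8)-epicatechin-(4β→8)-epicatechin-(4β→8)-catechin ⇐ its nonadeca-O-benzyl ether (hydrogenolysis). Each epicatechin ring C ⇐ a 4β-aryl-flav-2-ene, by epoxidation of C2=C3 anti to the C4 aryl and anti hydride opening at C2.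
3. Each flav-2-ene ⇐ phloroglucinol + an (E)-enone on C8 of the unit below: C4–C4a by chiral-acid Friedel–Crafts conjugate addition, O1–C2 by hemiketalisation and dehydration.
4. Each enone ⇐ a C8 aldehyde (NBS; n-BuLi, DMF) + 3′,4′-bis(benzyloxy)acetophenone (Claisen–Schmidt). The first aldehyde comes from (+)-catechin, which is the bottom unit.
5. Ring order: ring C of unit 3 (step 7), then ring C of unit 2 (step 14), then ring C of unit 1 (step 21). Rings A come intact from phloroglucinol, rings B from the acetophenone.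

Key step: step 7

Convention: flavan numbering; units are numbered 1 (top, free C8) to 4 (bottom, catechin); "4β" means the C4–aryl bond lies on the face it occupies in the target (trans to the 3-oxygen of the finished epicatechin unit).

Assumption: one enantiomer of the chiral acid sends phloroglucinol to the enone face giving the 4β configuration; it is identified in a first screen and used in steps 7, 14 and 21.

**Route**

Step 1
Reactants: 1 (+)-catechin; 2 benzyl bromide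
Product: 3 5,7,3′,4′-tetra-O-benzyl-(+)-catechin
Conditions: BnBr (4.4 equiv), K2CO3, DMF, 0 °C → rt, Ar
Reagents that add atoms: benzyl bromide (compound 2), BrCc1ccccc1
Why: Williamson etherification in which carbonate deprotonates only the four phenols, so the secondary 3-OH stays free and no stereocentre is touched.

Step 2
Reactants: 3 5,7,3′,4′-tetra-O-benzyl-(+)-catechin; 2 benzyl bromide
Product: 4 3,5,7,3′,4′-penta-O-benzyl-(+)-catechin
Conditions: NaH, BnBr, DMF, 0 °C → rt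
Reagents that add atoms: benzyl bromide (compound 2), BrCc1ccccc1
Why: Williamson etherification of the sodium alkoxide of the 3-OH; with every phenol capped, C2 cannot epimerise by ring opening.

Step 3
Reactants: 4 3,5,7,3′,4′-penta-O-benzyl-(+)-catechin
Product: 5 8-bromo-3,5,7,3′,4′-penta-O-benzylcatechin
Conditions: NBS (1.0 equiv), CH2Cl2, −78 °C → rt
Reagents that add atoms: N-bromosuccinimide, O=C1CCC(=O)N1Br
Why: Electrophilic aromatic bromination of the most electron-rich ring (ring A) at C8, which lies between O1 and one benzyloxy group and is less hindered than C6 between two benzyloxy groups.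

Step 4
Reactants: 5 8-bromo-3,5,7,3′,4′-penta-O-benzylcatechin
Product: 7 3,5,7,3′,4′-penta-O-benzylcatechin-8-carbaldehyde, via aryllithium 6 (not isolated)
Conditions: n-BuLi, THF, −78 °C; DMF, −78 → 0 °C; H2O
Reagents that add atoms: N,N-dimethylformamide, CN(C)C=O
Why: Lithium–bromine exchange at −78 °C outruns benzylic deprotonation, and the aryllithium is formylated by DMF (Bouveault-type formylation).

Step 5
Reactants: 8 3′,4′-dihydroxyacetophenone; 2 benzyl bromide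
Product: 9 3′,4′-bis(benzyloxy)acetophenone
Conditions: BnBr, K2CO3, DMF, 60 °C
Reagents that add atoms: benzyl bromide (compound 2), BrCc1ccccc1
Why: Williamson etherification of the two catechol hydroxyls.

Step 6
Reactants: 7 3,5,7,3′,4′-penta-O-benzylcatechin-8-carbaldehyde; 9 3′,4′-bis(benzyloxy)acetophenone
Product: 10 (E)-1-[3,4-bis(benzyloxy)phenyl]-3-(3,5,7,3′,4′-penta-O-benzylcatechin-8-yl)prop-2-en-1-one
Conditions: KOH, EtOH/THF, 50 °C
Reagents that add atoms: none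
Why: Claisen–Schmidt condensation in which only the ketone can enolise and the aldehyde has no α-hydrogen; E1cB loss of water gives the conjugated E-enone.

Step 7
Reactants: 10 (E)-enone on C8 of unit 4; 11 phloroglucinol
Product: 14 2-[3,4-bis(benzyloxy)phenyl]-4β-(3,5,7,3′,4′-penta-O-benzylcatechin-8-yl)-4H-chromene-5,7-diol (5,7-dihydroxyflav-2-ene of unit 3 on unit 4), via Michael adduct ketone 12 (not isolated), via cyclic hemiketal 13 (not isolated)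
Conditions: 3,3′-bis(2,4,6-triisopropylphenyl)-1,1′-binaphthyl-2,2′-diyl N-triflylphosphoramide (10 mol%, whichever enantiomer leads to the 4β configuration), phloroglucinol (5 equiv), 5 Å MS, CH2Cl2/Et2O, 0 °C → rt, Ar
Reagents that add atoms: none
Why: The N-triflylphosphoramide activates the enone carbonyl of 10 by hydrogen bonding and holds a phloroglucinol hydroxyl on its phosphoryl oxygen, so that a ring carbon of phloroglucinol adds to the β-carbon in a Friedel–Crafts conjugate addition (C4–C4a), giving ketone 12. The closest known reaction type is the chiral-acid or organocatalytic Friedel–Crafts addition and cyclodehydration of electron-rich phenols and naphthols with enones to 4-substituted 4H-chromenes. Ring C of unit 3 closes by 6-exo-trig attack of a flanking phenol oxygen on the ketone (hemiketal 13), and acid-catalysed loss of water over the sieves gives the aryl-conjugated enol ether (O1–C2, C2=C3). The one new stereocentre, C4, is set by the chiral acid, which shields one face of the bound enone; the C2 and C3 centres of unit 4 are too remote to steer, but they make the two C4 epimers diastereomers, so the minor one should be removable by chromatography. No regioselectivity is needed because the three carbons and three oxygens of phloroglucinol are equivalent and the 4→8 connectivity is fixed by the position of the aldehyde, while the excess of phloroglucinol suppresses a second alkylation of the product.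

Step 8
Reactants: 14 5,7-dihydroxyflav-2-ene of unit 3 on unit 4; 2 benzyl bromide
Product: 15 5,7-di-O-benzyl ether of 14
Conditions: BnBr, K2CO3, DMF, rt, Ar (directly after step 7)
Reagents that add atoms: benzyl bromide (compound 2), BrCc1ccccc1
Why: Williamson etherification of the two phenols under carbonate conditions too mild to touch the enol ether or the C4–H.

Step 9
Reactants: 15 5,7-di-O-benzyl flav-2-ene of unit 3 on unit 4
Product: 17 5,7,3′,4′-tetra-O-benzylepicatechin-(4β→8)-3,5,7,3′,4′-penta-O-benzylcatechin (free 3-OH on unit 3), via 2α,3α-epoxide 16 (not isolated)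
Conditions: DMDO, acetone/CH2Cl2, −40 °C; evaporate cold; LiBHEt3, THF, −78 → 0 °C
Reagents that add atoms: dimethyldioxirane, CC1(C)OO1
Why: Dioxirane epoxidation of the enol ether should occur anti to the pseudoaxial C4 aryl (fixing C3–O α), and LiBHEt3 should then open the epoxide at the aryl- and O1-activated C2 in an SN2-type anti fashion, as in hydride openings of 1-aryl-1,2-anhydro sugars, so that hydrogen enters β and the 2,3-cis-3,4-trans array of an epicatechin unit results.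

Step 10
Reactants: 17 dimer with free 3-OH on unit 3; 2 benzyl bromide
Product: 18 penta-O-benzylepicatechin-(4β→8)-penta-O-benzylcatechin (deca-O-benzyl dimer)
Conditions: NaH, BnBr, DMF, 0 °C → rt
Reagents that add atoms: benzyl bromide (compound 2), BrCc1ccccc1
Why: Williamson etherification of the hindered axial secondary alcohol through its sodium alkoxide; no acidic C–H competes.

Step 11
Reactants: 18 deca-O-benzyl dimer
Product: 19 8-bromo derivative of 18 (bromine on C8 of unit 3)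
Conditions: NBS (1.0 equiv), CH2Cl2, −78 °C
Reagents that add atoms: N-bromosuccinimide, O=C1CCC(=O)N1Br
Why: Electrophilic aromatic bromination with one equivalent of NBS at the only C8–H, which is less hindered than the two C6–H positions, each flanked by two benzyloxy groups, as in step 3.

Step 12
Reactants: 19 8-bromo dimer
Product: 21 8-carbaldehyde of 18 (CHO on C8 of unit 3), via aryllithium 20 (not isolated)
Conditions: n-BuLi, THF, −78 °C; DMF, −78 → 0 °C; H2O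
Reagents that add atoms: N,N-dimethylformamide, CN(C)C=O
Why: Lithium–bromine exchange followed by Bouveault-type formylation, as in step 4; benzyl ethers and the interflavan bond are inert to n-BuLi at −78 °C.

Step 13
Reactants: 21 dimer 8-carbaldehyde; 9 3′,4′-bis(benzyloxy)acetophenone
Product: 22 (E)-enone on C8 of unit 3 of the dimer
Conditions: KOH, EtOH/THF, 50 °C
Reagents that add atoms: none
Why: Claisen–Schmidt condensation of a non-enolisable aldehyde with the acetophenone enolate, giving the E-enone after E1cB dehydration.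

Step 14
Reactants: 22 (E)-enone on C8 of unit 3; 11 phloroglucinol
Product: 25 5,7-dihydroxyflav-2-ene of unit 2 bonded 4β→8 to dimer 18, via Michael adduct ketone 23 (not isolated), via cyclic hemiketal 24 (not isolated)
Conditions: N-triflylphosphoramide of step 7 (10 mol%, the enantiomer that gives the 4β product), phloroglucinol (5 equiv), 5 Å MS, CH2Cl2/Et2O, 0 °C → rt, Ar
Reagents that add atoms: none
Why: The same Friedel–Crafts conjugate addition, 6-exo-trig hemiketalisation and dehydration as in step 7; C4 of unit 2 is set by the chiral acid, and the weak acid at low temperature should leave the existing 4→8 bond intact.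

Step 15
Reactants: 25 5,7-dihydroxyflav-2-ene of unit 2 on the dimer; 2 benzyl bromide
Product: 26 5,7-di-O-benzyl ether of 25
Conditions: BnBr, K2CO3, DMF, rt, Ar
Reagents that add atoms: benzyl bromide (compound 2), BrCc1ccccc1
Why: Williamson etherification of the two phenols, as in step 8.

Step 16
Reactants: 26 5,7-di-O-benzyl flav-2-ene of unit 2 on the dimer
Product: 28 tetra-O-benzylepicatechin-(4β→8)-penta-O-benzylepicatechin-(4β→8)-penta-O-benzylcatechin (free 3-OH on unit 2), via 2α,3α-epoxide 27 (not isolated)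
Conditions: DMDO, acetone/CH2Cl2, −40 °C; evaporate cold; LiBHEt3, THF, −78 → 0 °C
Reagents that add atoms: dimethyldioxirane, CC1(C)OO1
Why: Dioxirane epoxidation anti to the C4 aryl and SN2-type anti hydride opening at C2, as in step 9, relay C4 to C3 (O α) and C2 (H β) of unit 2.

Step 17
Reactants: 28 trimer with free 3-OH on unit 2; 2 benzyl bromide
Product: 29 pentadeca-O-benzyl epicatechin-(4β→8)-epicatechin-(4β→8)-catechin
Conditions: NaH, BnBr, DMF, 0 °C → rt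
Reagents that add atoms: benzyl bromide (compound 2), BrCc1ccccc1
Why: Williamson etherification of the secondary alkoxide, as in step 10.

Step 18
Reactants: 29 pentadeca-O-benzyl trimer
Product: 30 8-bromo derivative of 29 (bromine on C8 of unit 2)
Conditions: NBS (1.0 equiv), CH2Cl2, −78 °C
Reagents that add atoms: N-bromosuccinimide, O=C1CCC(=O)N1Br
Why: Electrophilic aromatic bromination at the single C8–H, favoured over the three more hindered C6–H positions, as in steps 3 and 11.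

Step 19
Reactants: 30 8-bromo trimer
Product: 32 8-carbaldehyde of 29 (CHO on C8 of unit 2), via aryllithium 31 (not isolated)
Conditions: n-BuLi, THF, −78 °C; DMF, −78 → 0 °C; H2O
Reagents that add atoms: N,N-dimethylformamide, CN(C)C=O
Why: Lithium–bromine exchange and Bouveault-type formylation, as in steps 4 and 12.

Step 20
Reactants: 32 trimer 8-carbaldehyde; 9 3′,4′-bis(benzyloxy)acetophenone
Product: 33 (E)-enone on C8 of unit 2 of the trimer
Conditions: KOH, EtOH/THF, 50 °C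
Reagents that add atoms: none
Why: Claisen–Schmidt condensation, as in steps 6 and 13.

Step 21
Reactants: 33 (E)-enone on C8 of unit 2; 11 phloroglucinol
Product: 36 5,7-dihydroxyflav-2-ene of unit 1 bonded 4β→8 to trimer 29, via Michael adduct ketone 34 (not isolated), via cyclic hemiketal 35 (not isolated)
Conditions: N-triflylphosphoramide of step 7 (10 mol%, the enantiomer that gives the 4β product), phloroglucinol (5 equiv), 5 Å MS, CH2Cl2/Et2O, 0 °C → rt, Ar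
Reagents that add atoms: none
Why: The same chiral-acid Friedel–Crafts conjugate addition, 6-exo-trig hemiketalisation and dehydration as in step 7, with C4 of unit 1 set by the catalyst.

Step 22
Reactants: 36 5,7-dihydroxyflav-2-ene of unit 1 on the trimer; 2 benzyl bromide
Product: 37 5,7-di-O-benzyl ether of 36
Conditions: BnBr, K2CO3, DMF, rt, Ar
Reagents that add atoms: benzyl bromide (compound 2), BrCc1ccccc1
Why: Williamson etherification of the two phenols, as in step 8.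

Step 23
Reactants: 37 5,7-di-O-benzyl flav-2-ene of unit 1 on the trimer
Product: 39 nonadeca-O-benzyl tetramer (free 3-OH on unit 1), via 2α,3α-epoxide 38 (not isolated)
Conditions: DMDO, acetone/CH2Cl2, −40 °C; evaporate cold; LiBHEt3, THF, −78 → 0 °C
Reagents that add atoms: dimethyldioxirane, CC1(C)OO1
Why: Dioxirane epoxidation anti to the C4 aryl and SN2-type anti hydride opening at C2, as in step 9, set C3 and C2 of unit 1.

Step 24
Reactants: 39 nonadeca-O-benzyl tetramer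
Product: 40 epicatechin-(4β→8)-epicatechin-(4β→8)-epicatechin-(4β→8)-catechin (the target)
Conditions: H2 (1 atm), Pd(OH)2/C, THF/MeOH/H2O, rt
Reagents that add atoms: none
Why: Catalytic hydrogenolysis of the nineteen benzyl ethers under neutral conditions, which should leave the interflavan bonds and every stereocentre untouched.

**Compound list**

1 | (+)-catechin (2R,3S) | c1c(O)cc(O)c2c1O[C@H](c1ccc(O)c(O)c1)[C@@H](O)C2 | starting material
2 | benzyl bromide | BrCc1ccccc1 | starting material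
3 | 5,7,3′,4′-tetra-O-benzyl-(+)-catechin | c1c(OCc3ccccc3)cc(OCc3ccccc3)c2c1O[C@H](c1ccc(OCc3ccccc3)c(OCc3ccccc3)c1)[C@@H](O)C2 | intermediate
4 | 3,5,7,3′,4′-penta-O-benzyl-(+)-catechin | c1c(OCc3ccccc3)cc(OCc3ccccc3)c2c1O[C@H](c1ccc(OCc3ccccc3)c(OCc3ccccc3)c1)[C@@H](OCc3ccccc3)C2 | intermediate
5 | 8-bromo-3,5,7,3′,4′-penta-O-benzylcatechin | Brc1c(OCc3ccccc3)cc(OCc3ccccc3)c2c1O[C@H](c1ccc(OCc3ccccc3)c(OCc3ccccc3)c1)[C@@H](OCc3ccccc3)C2 | intermediate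
6 | 8-lithio-3,5,7,3′,4′-penta-O-benzylcatechin | [Li]c1c(OCc3ccccc3)cc(OCc3ccccc3)c2c1O[C@H](c1ccc(OCc3ccccc3)c(OCc3ccccc3)c1)[C@@H](OCc3ccccc3)C2 | intermediate
7 | 3,5,7,3′,4′-penta-O-benzylcatechin-8-carbaldehyde | O=Cc1c(OCc3ccccc3)cc(OCc3ccccc3)c2c1O[C@H](c1ccc(OCc3ccccc3)c(OCc3ccccc3)c1)[C@@H](OCc3ccccc3)C2 | intermediate
8 | 3′,4′-dihydroxyacetophenone | CC(=O)c1ccc(O)c(O)c1 | starting material
9 | 3′,4′-bis(benzyloxy)acetophenone | CC(=O)c1ccc(OCc2ccccc2)c(OCc2ccccc2)c1 | intermediate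
10 | (E)-enone: C8 of penta-O-benzylcatechin on the β-carbon, 3,4-bis(benzyloxy)phenyl on the carbonyl | O=C(/C=C/c1c(OCc3ccccc3)cc(OCc3ccccc3)c2c1O[C@H](c1ccc(OCc3ccccc3)c(OCc3ccccc3)c1)[C@@H](OCc3ccccc3)C2)c1ccc(OCc3ccccc3)c(OCc3ccccc3)c1 | intermediate
11 | phloroglucinol | Oc1cc(O)cc(O)c1 | starting material
12 | Michael adduct ketone: 1-[3,4-bis(benzyloxy)phenyl]-3-(penta-O-benzylcatechin-8-yl)-3-(2,4,6-trihydroxyphenyl)propan-1-one, new centre as C4 of unit 3 | O=C(c1ccc(OCc3ccccc3)c(OCc3ccccc3)c1)C[C@H](c1c(O)cc(O)cc1O)c1c(OCc3ccccc3)cc(OCc3ccccc3)c2c1O[C@H](c1ccc(OCc3ccccc3)c(OCc3ccccc3)c1)[C@@H](OCc3ccccc3)C2 | intermediate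
13 | cyclic hemiketal: 2,5,7-trihydroxyflavan of unit 3 (either C2 anomer) on unit 4 | c1c(O)cc(O)c2c1OC(O)(c1ccc(OCc3ccccc3)c(OCc3ccccc3)c1)C[C@H]2c1c(OCc3ccccc3)cc(OCc3ccccc3)c2c1O[C@H](c1ccc(OCc3ccccc3)c(OCc3ccccc3)c1)[C@@H](OCc3ccccc3)C2 | intermediate
14 | 5,7-dihydroxy-4β-aryl-flav-2-ene (unit 3) on unit 4 | c1c(O)cc(O)c2c1OC(c1ccc(OCc3ccccc3)c(OCc3ccccc3)c1)=C[C@H]2c1c(OCc3ccccc3)cc(OCc3ccccc3)c2c1O[C@H](c1ccc(OCc3ccccc3)c(OCc3ccccc3)c1)[C@@H](OCc3ccccc3)C2 | intermediate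
15 | 5,7-di-O-benzyl ether of 14 | c1c(OCc3ccccc3)cc(OCc3ccccc3)c2c1OC(c1ccc(OCc3ccccc3)c(OCc3ccccc3)c1)=C[C@H]2c1c(OCc3ccccc3)cc(OCc3ccccc3)c2c1O[C@H](c1ccc(OCc3ccccc3)c(OCc3ccccc3)c1)[C@@H](OCc3ccccc3)C2 | intermediate
16 | 2α,3α-epoxide of 15 (oxygen anti to the C4 aryl) | c1c(OCc3ccccc3)cc(OCc3ccccc3)c2c1O[C@@]4(c1ccc(OCc3ccccc3)c(OCc3ccccc3)c1)[C@H](O4)[C@H]2c1c(OCc3ccccc3)cc(OCc3ccccc3)c2c1O[C@H](c1ccc(OCc3ccccc3)c(OCc3ccccc3)c1)[C@@H](OCc3ccccc3)C2 | intermediate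
17 | 5,7,3′,4′-tetra-O-benzylepicatechin-(4β→8)-penta-O-benzylcatechin (free 3-OH on unit 3) | c1c(OCc3ccccc3)cc(OCc3ccccc3)c2c1O[C@H](c1ccc(OCc3ccccc3)c(OCc3ccccc3)c1)[C@H](O)[C@H]2c1c(OCc3ccccc3)cc(OCc3ccccc3)c2c1O[C@H](c1ccc(OCc3ccccc3)c(OCc3ccccc3)c1)[C@@H](OCc3ccccc3)C2 | intermediate
18 | penta-O-benzylepicatechin-(4β→8)-penta-O-benzylcatechin | c1c(OCc3ccccc3)cc(OCc3ccccc3)c2c1O[C@H](c1ccc(OCc3ccccc3)c(OCc3ccccc3)c1)[C@H](OCc3ccccc3)[C@H]2c1c(OCc3ccccc3)cc(OCc3ccccc3)c2c1O[C@H](c1ccc(OCc3ccccc3)c(OCc3ccccc3)c1)[C@@H](OCc3ccccc3)C2 | intermediate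
19 | 8-bromo derivative of 18 (C8 of unit 3) | Brc1c(OCc3ccccc3)cc(OCc3ccccc3)c2c1O[C@H](c1ccc(OCc3ccccc3)c(OCc3ccccc3)c1)[C@H](OCc3ccccc3)[C@H]2c1c(OCc3ccccc3)cc(OCc3ccccc3)c2c1O[C@H](c1ccc(OCc3ccccc3)c(OCc3ccccc3)c1)[C@@H](OCc3ccccc3)C2 | intermediate
20 | 8-lithio derivative of 18 (C8 of unit 3) | [Li]c1c(OCc3ccccc3)cc(OCc3ccccc3)c2c1O[C@H](c1ccc(OCc3ccccc3)c(OCc3ccccc3)c1)[C@H](OCc3ccccc3)[C@H]2c1c(OCc3ccccc3)cc(OCc3ccccc3)c2c1O[C@H](c1ccc(OCc3ccccc3)c(OCc3ccccc3)c1)[C@@H](OCc3ccccc3)C2 | intermediate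
21 | 8-carbaldehyde of 18 (C8 of unit 3) | O=Cc1c(OCc3ccccc3)cc(OCc3ccccc3)c2c1O[C@H](c1ccc(OCc3ccccc3)c(OCc3ccccc3)c1)[C@H](OCc3ccccc3)[C@H]2c1c(OCc3ccccc3)cc(OCc3ccccc3)c2c1O[C@H](c1ccc(OCc3ccccc3)c(OCc3ccccc3)c1)[C@@H](OCc3ccccc3)C2 | intermediate
22 | (E)-enone on C8 of unit 3 of the dimer | O=C(/C=C/c1c(OCc3ccccc3)cc(OCc3ccccc3)c2c1O[C@H](c1ccc(OCc3ccccc3)c(OCc3ccccc3)c1)[C@H](OCc3ccccc3)[C@H]2c1c(OCc3ccccc3)cc(OCc3ccccc3)c2c1O[C@H](c1ccc(OCc3ccccc3)c(OCc3ccccc3)c1)[C@@H](OCc3ccccc3)C2)c1ccc(OCc3ccccc3)c(OCc3ccccc3)c1 | intermediate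
23 | Michael adduct ketone of 22 with phloroglucinol (new centre as C4 of unit 2) | O=C(c1ccc(OCc3ccccc3)c(OCc3ccccc3)c1)C[C@H](c1c(O)cc(O)cc1O)c1c(OCc3ccccc3)cc(OCc3ccccc3)c2c1O[C@H](c1ccc(OCc3ccccc3)c(OCc3ccccc3)c1)[C@H](OCc3ccccc3)[C@H]2c1c(OCc3ccccc3)cc(OCc3ccccc3)c2c1O[C@H](c1ccc(OCc3ccccc3)c(OCc3ccccc3)c1)[C@@H](OCc3ccccc3)C2 | intermediate
24 | cyclic hemiketal of unit 2 (either C2 anomer) on the dimer | c1c(O)cc(O)c2c1OC(O)(c1ccc(OCc3ccccc3)c(OCc3ccccc3)c1)C[C@H]2c1c(OCc3ccccc3)cc(OCc3ccccc3)c2c1O[C@H](c1ccc(OCc3ccccc3)c(OCc3ccccc3)c1)[C@H](OCc3ccccc3)[C@H]2c1c(OCc3ccccc3)cc(OCc3ccccc3)c2c1O[C@H](c1ccc(OCc3ccccc3)c(OCc3ccccc3)c1)[C@@H](OCc3ccccc3)C2 | intermediate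
25 | 5,7-dihydroxy-4β-aryl-flav-2-ene (unit 2) on the dimer | c1c(O)cc(O)c2c1OC(c1ccc(OCc3ccccc3)c(OCc3ccccc3)c1)=C[C@H]2c1c(OCc3ccccc3)cc(OCc3ccccc3)c2c1O[C@H](c1ccc(OCc3ccccc3)c(OCc3ccccc3)c1)[C@H](OCc3ccccc3)[C@H]2c1c(OCc3ccccc3)cc(OCc3ccccc3)c2c1O[C@H](c1ccc(OCc3ccccc3)c(OCc3ccccc3)c1)[C@@H](OCc3ccccc3)C2 | intermediate
26 | 5,7-di-O-benzyl ether of 25 | c1c(OCc3ccccc3)cc(OCc3ccccc3)c2c1OC(c1ccc(OCc3ccccc3)c(OCc3ccccc3)c1)=C[C@H]2c1c(OCc3ccccc3)cc(OCc3ccccc3)c2c1O[C@H](c1ccc(OCc3ccccc3)c(OCc3ccccc3)c1)[C@H](OCc3ccccc3)[C@H]2c1c(OCc3ccccc3)cc(OCc3ccccc3)c2c1O[C@H](c1ccc(OCc3ccccc3)c(OCc3ccccc3)c1)[C@@H](OCc3ccccc3)C2 | intermediate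
27 | 2α,3α-epoxide of 26 | c1c(OCc3ccccc3)cc(OCc3ccccc3)c2c1O[C@@]4(c1ccc(OCc3ccccc3)c(OCc3ccccc3)c1)[C@H](O4)[C@H]2c1c(OCc3ccccc3)cc(OCc3ccccc3)c2c1O[C@H](c1ccc(OCc3ccccc3)c(OCc3ccccc3)c1)[C@H](OCc3ccccc3)[C@H]2c1c(OCc3ccccc3)cc(OCc3ccccc3)c2c1O[C@H](c1ccc(OCc3ccccc3)c(OCc3ccccc3)c1)[C@@H](OCc3ccccc3)C2 | intermediate
28 | tetra-O-benzylepicatechin-(4β→8)-penta-O-benzylepicatechin-(4β→8)-penta-O-benzylcatechin (free 3-OH on unit 2) | c1c(OCc3ccccc3)cc(OCc3ccccc3)c2c1O[C@H](c1ccc(OCc3ccccc3)c(OCc3ccccc3)c1)[C@H](O)[C@H]2c1c(OCc3ccccc3)cc(OCc3ccccc3)c2c1O[C@H](c1ccc(OCc3ccccc3)c(OCc3ccccc3)c1)[C@H](OCc3ccccc3)[C@H]2c1c(OCc3ccccc3)cc(OCc3ccccc3)c2c1O[C@H](c1ccc(OCc3ccccc3)c(OCc3ccccc3)c1)[C@@H](OCc3ccccc3)C2 | intermediate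
29 | pentadeca-O-benzyl epicatechin-(4β→8)-epicatechin-(4β→8)-catechin | c1c(OCc3ccccc3)cc(OCc3ccccc3)c2c1O[C@H](c1ccc(OCc3ccccc3)c(OCc3ccccc3)c1)[C@H](OCc3ccccc3)[C@H]2c1c(OCc3ccccc3)cc(OCc3ccccc3)c2c1O[C@H](c1ccc(OCc3ccccc3)c(OCc3ccccc3)c1)[C@H](OCc3ccccc3)[C@H]2c1c(OCc3ccccc3)cc(OCc3ccccc3)c2c1O[C@H](c1ccc(OCc3ccccc3)c(OCc3ccccc3)c1)[C@@H](OCc3ccccc3)C2 | intermediate
30 | 8-bromo derivative of 29 (C8 of unit 2) | Brc1c(OCc3ccccc3)cc(OCc3ccccc3)c2c1O[C@H](c1ccc(OCc3ccccc3)c(OCc3ccccc3)c1)[C@H](OCc3ccccc3)[C@H]2c1c(OCc3ccccc3)cc(OCc3ccccc3)c2c1O[C@H](c1ccc(OCc3ccccc3)c(OCc3ccccc3)c1)[C@H](OCc3ccccc3)[C@H]2c1c(OCc3ccccc3)cc(OCc3ccccc3)c2c1O[C@H](c1ccc(OCc3ccccc3)c(OCc3ccccc3)c1)[C@@H](OCc3ccccc3)C2 | intermediate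
31 | 8-lithio derivative of 29 (C8 of unit 2) | [Li]c1c(OCc3ccccc3)cc(OCc3ccccc3)c2c1O[C@H](c1ccc(OCc3ccccc3)c(OCc3ccccc3)c1)[C@H](OCc3ccccc3)[C@H]2c1c(OCc3ccccc3)cc(OCc3ccccc3)c2c1O[C@H](c1ccc(OCc3ccccc3)c(OCc3ccccc3)c1)[C@H](OCc3ccccc3)[C@H]2c1c(OCc3ccccc3)cc(OCc3ccccc3)c2c1O[C@H](c1ccc(OCc3ccccc3)c(OCc3ccccc3)c1)[C@@H](OCc3ccccc3)C2 | intermediate
32 | 8-carbaldehyde of 29 (C8 of unit 2) | O=Cc1c(OCc3ccccc3)cc(OCc3ccccc3)c2c1O[C@H](c1ccc(OCc3ccccc3)c(OCc3ccccc3)c1)[C@H](OCc3ccccc3)[C@H]2c1c(OCc3ccccc3)cc(OCc3ccccc3)c2c1O[C@H](c1ccc(OCc3ccccc3)c(OCc3ccccc3)c1)[C@H](OCc3ccccc3)[C@H]2c1c(OCc3ccccc3)cc(OCc3ccccc3)c2c1O[C@H](c1ccc(OCc3ccccc3)c(OCc3ccccc3)c1)[C@@H](OCc3ccccc3)C2 | intermediate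
33 | (E)-enone on C8 of unit 2 of the trimer | O=C(/C=C/c1c(OCc3ccccc3)cc(OCc3ccccc3)c2c1O[C@H](c1ccc(OCc3ccccc3)c(OCc3ccccc3)c1)[C@H](OCc3ccccc3)[C@H]2c1c(OCc3ccccc3)cc(OCc3ccccc3)c2c1O[C@H](c1ccc(OCc3ccccc3)c(OCc3ccccc3)c1)[C@H](OCc3ccccc3)[C@H]2c1c(OCc3ccccc3)cc(OCc3ccccc3)c2c1O[C@H](c1ccc(OCc3ccccc3)c(OCc3ccccc3)c1)[C@@H](OCc3ccccc3)C2)c1ccc(OCc3ccccc3)c(OCc3ccccc3)c1 | intermediate
34 | Michael adduct ketone of 33 with phloroglucinol (new centre as C4 of unit 1) | O=C(c1ccc(OCc3ccccc3)c(OCc3ccccc3)c1)C[C@H](c1c(O)cc(O)cc1O)c1c(OCc3ccccc3)cc(OCc3ccccc3)c2c1O[C@H](c1ccc(OCc3ccccc3)c(OCc3ccccc3)c1)[C@H](OCc3ccccc3)[C@H]2c1c(OCc3ccccc3)cc(OCc3ccccc3)c2c1O[C@H](c1ccc(OCc3ccccc3)c(OCc3ccccc3)c1)[C@H](OCc3ccccc3)[C@H]2c1c(OCc3ccccc3)cc(OCc3ccccc3)c2c1O[C@H](c1ccc(OCc3ccccc3)c(OCc3ccccc3)c1)[C@@H](OCc3ccccc3)C2 | intermediate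
35 | cyclic hemiketal of unit 1 (either C2 anomer) on the trimer | c1c(O)cc(O)c2c1OC(O)(c1ccc(OCc3ccccc3)c(OCc3ccccc3)c1)C[C@H]2c1c(OCc3ccccc3)cc(OCc3ccccc3)c2c1O[C@H](c1ccc(OCc3ccccc3)c(OCc3ccccc3)c1)[C@H](OCc3ccccc3)[C@H]2c1c(OCc3ccccc3)cc(OCc3ccccc3)c2c1O[C@H](c1ccc(OCc3ccccc3)c(OCc3ccccc3)c1)[C@H](OCc3ccccc3)[C@H]2c1c(OCc3ccccc3)cc(OCc3ccccc3)c2c1O[C@H](c1ccc(OCc3ccccc3)c(OCc3ccccc3)c1)[C@@H](OCc3ccccc3)C2 | intermediate
36 | 5,7-dihydroxy-4β-aryl-flav-2-ene (unit 1) on the trimer | c1c(O)cc(O)c2c1OC(c1ccc(OCc3ccccc3)c(OCc3ccccc3)c1)=C[C@H]2c1c(OCc3ccccc3)cc(OCc3ccccc3)c2c1O[C@H](c1ccc(OCc3ccccc3)c(OCc3ccccc3)c1)[C@H](OCc3ccccc3)[C@H]2c1c(OCc3ccccc3)cc(OCc3ccccc3)c2c1O[C@H](c1ccc(OCc3ccccc3)c(OCc3ccccc3)c1)[C@H](OCc3ccccc3)[C@H]2c1c(OCc3ccccc3)cc(OCc3ccccc3)c2c1O[C@H](c1ccc(OCc3ccccc3)c(OCc3ccccc3)c1)[C@@H](OCc3ccccc3)C2 | intermediate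
37 | 5,7-di-O-benzyl ether of 36 | c1c(OCc3ccccc3)cc(OCc3ccccc3)c2c1OC(c1ccc(OCc3ccccc3)c(OCc3ccccc3)c1)=C[C@H]2c1c(OCc3ccccc3)cc(OCc3ccccc3)c2c1O[C@H](c1ccc(OCc3ccccc3)c(OCc3ccccc3)c1)[C@H](OCc3ccccc3)[C@H]2c1c(OCc3ccccc3)cc(OCc3ccccc3)c2c1O[C@H](c1ccc(OCc3ccccc3)c(OCc3ccccc3)c1)[C@H](OCc3ccccc3)[C@H]2c1c(OCc3ccccc3)cc(OCc3ccccc3)c2c1O[C@H](c1ccc(OCc3ccccc3)c(OCc3ccccc3)c1)[C@@H](OCc3ccccc3)C2 | intermediate
38 | 2α,3α-epoxide of 37 | c1c(OCc3ccccc3)cc(OCc3ccccc3)c2c1O[C@@]4(c1ccc(OCc3ccccc3)c(OCc3ccccc3)c1)[C@H](O4)[C@H]2c1c(OCc3ccccc3)cc(OCc3ccccc3)c2c1O[C@H](c1ccc(OCc3ccccc3)c(OCc3ccccc3)c1)[C@H](OCc3ccccc3)[C@H]2c1c(OCc3ccccc3)cc(OCc3ccccc3)c2c1O[C@H](c1ccc(OCc3ccccc3)c(OCc3ccccc3)c1)[C@H](OCc3ccccc3)[C@H]2c1c(OCc3ccccc3)cc(OCc3ccccc3)c2c1O[C@H](c1ccc(OCc3ccccc3)c(OCc3ccccc3)c1)[C@@H](OCc3ccccc3)C2 | intermediate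
39 | nonadeca-O-benzyl tetramer: tetra-O-benzylepicatechin-(4β→8)-penta-O-benzylepicatechin-(4β→8)-penta-O-benzylepicatechin-(4β→8)-penta-O-benzylcatechin (free 3-OH on unit 1) | c1c(OCc3ccccc3)cc(OCc3ccccc3)c2c1O[C@H](c1ccc(OCc3ccccc3)c(OCc3ccccc3)c1)[C@H](O)[C@H]2c1c(OCc3ccccc3)cc(OCc3ccccc3)c2c1O[C@H](c1ccc(OCc3ccccc3)c(OCc3ccccc3)c1)[C@H](OCc3ccccc3)[C@H]2c1c(OCc3ccccc3)cc(OCc3ccccc3)c2c1O[C@H](c1ccc(OCc3ccccc3)c(OCc3ccccc3)c1)[C@H](OCc3ccccc3)[C@H]2c1c(OCc3ccccc3)cc(OCc3ccccc3)c2c1O[C@H](c1ccc(OCc3ccccc3)c(OCc3ccccc3)c1)[C@@H](OCc3ccccc3)C2 | intermediate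
40 | epicatechin-(4β→8)-epicatechin-(4β→8)-epicatechin-(4β→8)-catechin (the target) | Oc1cc(O)c2c(c1)O[C@H](c1ccc(O)c(O)c1)[C@H](O)[C@H]2c1c(O)cc(O)c2c1O[C@H](c1ccc(O)c(O)c1)[C@H](O)[C@H]2c1c(O)cc(O)c2c1O[C@H](c1ccc(O)c(O)c1)[C@H](O)[C@H]2c1c(O)cc(O)c2c1O[C@H](c1ccc(O)c(O)c1)[C@@H](O)C2 | target

**Step count and risks**

Total step count: 24. Longest linear sequence: 23 steps (steps 1–4 and 6–24, from (+)-catechin); step 5 is a one-step side branch.

Steps most likely to fail: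

1. Step 7 (the same risk recurs in steps 14 and 21). The acid may activate the twisted, donor-rich enone too weakly or with poor facial discrimination, and reversible ipso-protonation of the adduct could erode the C4 configuration before ring closure. The fallback uses known chemistry and gives up the annulation for this unit; it sets out from compounds 3 and 4 and comes back at compound 17. Compound 3 is oxidised (Dess–Martin oxidation, CH2Cl2) to 5,7,3′,4′-tetra-O-benzylflavan-3-one F1. LiBH(s-Bu)3 (THF, −78 °C) reduces this from the face opposite the C2 aryl to 5,7,3′,4′-tetra-O-benzylepicatechin F2. DDQ with 2-ethoxyethanol in CH2Cl2 oxidises the benzylic C4 to 4β-(2-ethoxyethoxy)-5,7,3′,4′-tetra-O-benzylepicatechin F3. TiCl4 (CH2Cl2/THF, 0 °C) then ionises F3 in the presence of an excess of 4, whose C8 should attack the C4 cation trans to the 3-OH to give 17. The same electrophile F3 with 18 or 29 as the nucleophile would re-enter at 28 or 39.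

2. Step 9 (recurring in steps 16 and 23). The labile epoxide may ionise before hydride transfer, so that hydride arrives on the wrong face, or it may rearrange to the flavan-3-one by a 1,2-hydride shift.

3. Step 11 (recurring in step 18). Bromination may spread to the C6 positions of either unit in place of C8 of the top unit, giving regioisomeric aldehydes later. The fallback fixes the bromine at the monomer stage, where C8 selectivity is established; it sets out from compound 3 (by way of F1 and F2 as above) and compound 4 and comes back at compound 19. F2 is brominated (NBS, CH2Cl2, −78 °C) to 8-bromo-5,7,3′,4′-tetra-O-benzylepicatechin F4. DDQ with 2-ethoxyethanol gives 8-bromo-4β-(2-ethoxyethoxy)-5,7,3′,4′-tetra-O-benzylepicatechin F5. TiCl4-mediated coupling with an excess of 4 (CH2Cl2/THF, 0 °C; the bromine also blocks self-condensation of the electrophile) gives 8-bromo-5,7,3′,4′-tetra-O-benzylepicatechin-(4β→8)-penta-O-benzylcatechin F6. Benzylation of its free 3-OH (NaH, BnBr, DMF) gives 19.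

**Further compounds**

F1 | step 7 | 5,7,3′,4′-tetra-O-benzylflavan-3-one (2R) | c1c(OCc3ccccc3)cc(OCc3ccccc3)c2c1O[C@H](c1ccc(OCc3ccccc3)c(OCc3ccccc3)c1)C(=O)C2
F2 | step 7 | 5,7,3′,4′-tetra-O-benzylepicatechin | c1c(OCc3ccccc3)cc(OCc3ccccc3)c2c1O[C@H](c1ccc(OCc3ccccc3)c(OCc3ccccc3)c1)[C@H](O)C2
F3 | step 7 | 4β-(2-ethoxyethoxy)-5,7,3′,4′-tetra-O-benzylepicatechin | c1c(OCc3ccccc3)cc(OCc3ccccc3)c2c1O[C@H](c1ccc(OCc3ccccc3)c(OCc3ccccc3)c1)[C@H](O)[C@H]2OCCOCC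
F4 | step 11 | 8-bromo-5,7,3′,4′-tetra-O-benzylepicatechin | Brc1c(OCc3ccccc3)cc(OCc3ccccc3)c2c1O[C@H](c1ccc(OCc3ccccc3)c(OCc3ccccc3)c1)[C@H](O)C2
F5 | step 11 | 8-bromo-4β-(2-ethoxyethoxy)-5,7,3′,4′-tetra-O-benzylepicatechin | Brc1c(OCc3ccccc3)cc(OCc3ccccc3)c2c1O[C@H](c1ccc(OCc3ccccc3)c(OCc3ccccc3)c1)[C@H](O)[C@H]2OCCOCC
F6 | step 11 | 8-bromo-5,7,3′,4′-tetra-O-benzylepicatechin-(4β→8)-penta-O-benzylcatechin (free 3-OH on unit 3) | Brc1c(OCc3ccccc3)cc(OCc3ccccc3)c2c1O[C@H](c1ccc(OCc3ccccc3)c(OCc3ccccc3)c1)[C@H](O)[C@H]2c1c(OCc3ccccc3)cc(OCc3ccccc3)c2c1O[C@H](c1ccc(OCc3ccccc3)c(OCc3ccccc3)c1)[C@@H](OCc3ccccc3)C2
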